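## Analysis of the target

Putraflavone 19 is a biflavone of six rings. Unit 1 is the 5-hydroxy-7-methoxyflavone half (rings A1, C1, B1) and unit 2 the 5,7-dihydroxy-4'-methoxyflavone half (rings A2, C2, B2); one biaryl bond joins C3' of ring B1 to C8 of ring A2. There is no stereocenter, and the C3'–C8 axis, although flanked by three ortho substituents, has no assigned configuration. Four phenols, two of them chelated to a pyranone carbonyl (C5 of each unit), stand beside two aryl methyl ethers (C7 of unit 1, C4' of ring B2). Both phloroglucinol-type rings are easily iodinated or C-alkylated, and the pyranones open under hot strong base; a 5-hydroxy-8-arylflavone can also re-close to its 6-aryl isomer under hot strong acid. The difficulty is therefore not the skeleton but the placing of the two methyl groups among six similar oxygens, since no late selective methylation or demethylation can be trusted; the crowded bond between two electron-rich rings comes second. The strategy rests on ring A1: C4a bears the acyl carbon C4, C5 and C8a bear oxygens that end as hydroxyl and ring oxygen, and C7, para to C4a, bears the only methyl ether. That is the pattern of a triketide folded by Claisen acylation with its middle carbonyl held as a methyl enol ether, and a 4-methoxy-2-pyranone is such a chain in masked form.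

## Retrosynthetic reasoning

19 ⇒ 18. The last bonds cut are the three O–benzyl bonds at C5 and C7 of unit 2 and at C4' of ring B1. Every oxygen that must end as a phenol is carried as a benzyl ether and none as a methyl ether, so the final Lewis-acid debenzylation never has to tell one methyl ether from another. It also runs cold, away from the hot acid that could move the aryl group from C8 to C6.

18 ⇒ 17. Ring C1 is opened at O1–C2, which leads back to a 2'-hydroxychalcone. Ring A1 of 17 has two equivalent ortho hydroxyls, so either one closes to the same flavone and the other becomes the chelated 5-OH. The forward oxidative cyclisation forms the C–O bond and the C2=C3 unsaturation in one operation.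

17 ⇒ 15, through 16. This is the key disconnection: the C4a–C8a bond of ring A1 (equivalent to C4a–C5 while the ring is still symmetric) is cut. The ring unravels to the open-chain ester 16, which is stored as the pyranone 15. The cut is made here because this bond alone turns an aromatic ring with three differentiated oxygens into a chain in which those oxygens are already distinct: ester, enol ether and ketone. The forward step has to open the lactone with an alkoxide and then acylate the central methylene at the ester carbon.

15 ⇒ 12 + 13, through 14. The C4–C4a bond of unit 1 is cut between the ketone carbon and the pyranone methylene. The carbanion 14 from commercial 13 is the nucleophile and the N-methoxy-N-methylamide 12 the acyl donor. The amide stops at the ketone stage, which matters because the methylene of 15 is far more acidic than the methyl group of 13.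

12 ⇒ 10 + 11. The future C2=C3 bond of unit 1 is cut by a Horner–Wadsworth–Emmons disconnection. This places the cinnamoyl carbons on the aldehyde 10 with E geometry and brings in the amide in the same step.

10 ⇒ 6 + 9. The interflavone bond C3'–C8 is cut as a Suzuki–Miyaura coupling. It is made before ring A1 exists, so that the palladium step meets only one electron-rich ring and no acidic methylene. The iodide is put on unit 2 and the boron on ring B1, because an 8-borylated 5,7-dialkoxyflavone would lose boron readily.

6 ⇒ 5 ⇒ 4 ⇒ 2 + 3, and 2 ⇒ 1. The C8–I bond is cut first; in 5 both oxygens of ring A2 are alkylated, which directs an electrophile to C8. Unit 2 is then taken apart by the chalcone route: O1–C2 of ring C2 to 4, the enone C=C to ketone 2 and aldehyde 3, and the two benzyl ethers to 1. Building the flavone before halogenation avoids iodinating a free resorcinol, where two activated positions compete.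

9 ⇒ 8 ⇒ 7. The C–B bond is cut back to the bromide 8 and the benzyl ether to the commercial bromophenol 7.

## Alternatives that were turned down

Alternative 1: Ring C1 is cut at the aryl–oxygen bond O1–C8a. Forward, the 1,3-diketone A2, whose ring A1 portion bears fluorine ortho to the ketone, is treated with a carbonate base in a dipolar aprotic solvent. The enolate oxygen displaces fluoride through a Meisenheimer adduct and gives the protected biflavone A1.
- For: no oxidant is needed, so the electron-rich rings never meet an electrophilic halogen, and A2 can be assembled convergently by acylating a methyl ketone with a ring B1 ester. On both points it is at least as good as the chosen route.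
- Against: the fluorine of A2 sits on a ring with two alkoxy donors. Its only activator is a ketone that is part of a diketone enolate under the reaction conditions, so it accepts the Meisenheimer charge poorly. The substitution would need forcing conditions on the most elaborate intermediate.
- Against: the fluorinated, differently O-benzylated and O-methylated ring A1 portion needs its own synthesis, which must again tell three oxygens apart. A1 also keeps a peri methyl ether on unit 2 that must be cleaved beside the two methyl ethers of 19.
- Comparison: in place of the oxidant-free closure, the chosen route takes the pattern of ring A1 from commercial 13 through the folding of 16, and ends with benzyl ethers only.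

Alternative 2: Unit 1 is carried complete and ring C2 is cut at C2–C3. Forward, the phenacyl phosphorane A4, whose neighbouring phenol is held as a 4-methoxybenzoate, is heated. The ylide carbon adds to the ester carbonyl and a phosphine oxide is expelled, giving A3.
- For: the closure is neutral, needs neither strong base nor oxidant, and is regiochemically unambiguous. In mildness it is stronger than any ring closure of the chosen route.
- Against: ester carbonyls are poor partners for stabilised ylides, and in A4 the reacting aroyloxy group is wedged between ring B1 and the acyl group. Preparing A4 needs an α-halogenation of a ketone on an electron-rich, fully assembled biaryl, where nuclear halogenation competes.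
- Against: A3 carries two peri methyl ethers, a benzyl ether and an aroyl ester. That means three deprotection operations, two of them selective demethylations beside methyl ethers that must stay.
- Comparison: the special reaction is spent on ring C2, which ordinary chalcone chemistry makes in two steps. The real problem, 5-OH beside 7-OMe in unit 1, is left to a late demethylation, whereas the chosen route settles it constructively.

Alternative 3: Ring C1 is cut into three pieces at C4a–C4, C4–C3 and O1–C2: the iodophenol A6, a one-carbon carbonyl unit from the gas phase, and the terminal alkyne A7 on ring B1. Forward, a palladium–phosphine catalyst in a secondary amine joins them by oxidative addition, carbonyl insertion, alkynylation and conjugate addition of the phenol, giving A5.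
- For: three bonds and a ring form in one operation from two fragments of similar size. In convergence and bond count it is clearly stronger than the chosen key step, which forms one bond.
- Against: in A6 the iodine lies between a hydroxyl and a methoxy group with a further donor para. Oxidative addition and carbonyl insertion are then slow, and direct alkynylation without the carbonyl, which ends in a benzofuran, competes.
- Against: the ynone can close 5-exo to an aurone instead of 6-endo. A6 needs a regioselective iodination between two activated positions, and A7 needs an extra homologation of an aldehyde.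
- Against: A5 has peri methyl ethers in both units, so two selective demethylations follow.
- Comparison: the chosen route is longer and more linear. In return 16 can close only to the six-membered carbocycle, and the phenol pattern of 19 is reached without any demethylation.

Key step: step 10

Remark on the chemistry: the C3'–C8 axis is assumed not to be configurationally defined, so no control of axial chirality is attempted. Flavone numbering is used within each unit.

## Route

Step 1
Reactants: 1 1-(2,4,6-trihydroxyphenyl)ethanone
Product: 2 1-[2,4-bis(benzyloxy)-6-hydroxyphenyl]ethanone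
Conditions: BnBr (2.1 equiv), K2CO3, DMF, 0 °C to rt
Reagents that add atoms: benzyl bromide, BrCc1ccccc1
Why: Williamson ether synthesis; the para hydroxyl and one ortho hydroxyl are alkylated, after which the last hydroxyl is locked in a hydrogen bond to the ketone and is a poor nucleophile, so two equivalents should stop at the bis-ether.

Step 2
Reactants: 2 1-[2,4-bis(benzyloxy)-6-hydroxyphenyl]ethanone; 3 4-methoxybenzaldehyde
Product: 4 (E)-1-[2,4-bis(benzyloxy)-6-hydroxyphenyl]-3-(4-methoxyphenyl)prop-2-en-1-one
Conditions: KOH, EtOH/H2O, rt; then aq. HCl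
Reagents that add atoms: none
Why: Claisen–Schmidt condensation of a methyl ketone with a non-enolisable aldehyde; elimination of the aldol under equilibrating conditions should give the E enone.

Step 3
Reactants: 4 (E)-1-[2,4-bis(benzyloxy)-6-hydroxyphenyl]-3-(4-methoxyphenyl)prop-2-en-1-one
Product: 5 5,7-bis(benzyloxy)-2-(4-methoxyphenyl)-4H-chromen-4-one
Conditions: I2 (cat.), DMSO, 120 °C
Reagents that add atoms: none
Why: Oxidative cyclisation of a 2'-hydroxychalcone (oxa-Michael closure, iodination next to the carbonyl, loss of HI), with DMSO returning HI to I2; the catalytic charge keeps the acid level low for the peri benzyl ether.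

Step 4
Reactants: 5 5,7-bis(benzyloxy)-2-(4-methoxyphenyl)-4H-chromen-4-one
Product: 6 5,7-bis(benzyloxy)-8-iodo-2-(4-methoxyphenyl)-4H-chromen-4-one
Conditions: NIS, DMF, rt to 50 °C
Reagents that add atoms: N-iodosuccinimide, O=C1CCC(=O)N1I
Why: Electrophilic aromatic iodination; in a 5,7-dialkoxyflavone C8 is ortho to the 7-oxygen and para to the 5-oxygen and less crowded than C6, which lies between two benzyloxy groups. Ring B2 and C3 are deactivated by conjugation with the carbonyl.

Step 5
Reactants: 7 3-bromo-4-hydroxybenzaldehyde
Product: 8 4-(benzyloxy)-3-bromobenzaldehyde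
Conditions: BnBr, K2CO3, DMF, rt
Reagents that add atoms: benzyl bromide, BrCc1ccccc1
Why: Williamson ether synthesis on an acidic para-formyl phenol; nothing else in the molecule is alkylated.

Step 6
Reactants: 8 4-(benzyloxy)-3-bromobenzaldehyde
Product: 9 4-(benzyloxy)-3-(4,4,5,5-tetramethyl-1,3,2-dioxaborolan-2-yl)benzaldehyde
Conditions: B2pin2, PdCl2(dppf), KOAc, 1,4-dioxane, 90 °C
Reagents that add atoms: bis(pinacolato)diboron, CC1(C)OB(OC1(C)C)B1OC(C)(C)C(C)(C)O1
Why: Miyaura borylation; zerovalent palladium inserts into the C–Br bond and acetate assists transfer of boron, while the weak base avoids biaryl homocoupling and leaves the aldehyde alone.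

Step 7
Reactants: 6 5,7-bis(benzyloxy)-8-iodo-2-(4-methoxyphenyl)-4H-chromen-4-one; 9 4-(benzyloxy)-3-(4,4,5,5-tetramethyl-1,3,2-dioxaborolan-2-yl)benzaldehyde
Product: 10 4-(benzyloxy)-3-[5,7-bis(benzyloxy)-2-(4-methoxyphenyl)-4-oxo-4H-chromen-8-yl]benzaldehyde
Conditions: Pd(OAc)2, SPhos, K3PO4, toluene/H2O, 90 °C
Reagents that add atoms: none
Why: Suzuki–Miyaura coupling forming the C3'–C8 bond; the bulky electron-rich biarylphosphine supports oxidative addition of zerovalent palladium into the hindered, electron-rich C8–I bond and the transmetalation that leads to a tri-ortho-substituted biaryl. Aldehyde, pyranone and benzyl ethers are inert to phosphate base.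

Step 8
Reactants: 10 4-(benzyloxy)-3-[5,7-bis(benzyloxy)-2-(4-methoxyphenyl)-4-oxo-4H-chromen-8-yl]benzaldehyde; 11 diethyl {2-[methoxy(methyl)amino]-2-oxoethyl}phosphonate
Product: 12 (E)-3-{4-(benzyloxy)-3-[5,7-bis(benzyloxy)-2-(4-methoxyphenyl)-4-oxo-4H-chromen-8-yl]phenyl}-N-methoxy-N-methylprop-2-enamide
Conditions: NaH, THF, 0 °C to rt
Reagents that add atoms: none
Why: Horner–Wadsworth–Emmons olefination with a stabilised phosphonate carbanion, which should give the E alkene through reversible addition; the anion attacks only the aldehyde, the vinylogous-ester carbonyl of the flavone being too unreactive.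

Step 9
Reactants: 13 4-methoxy-6-methyl-2H-pyran-2-one; 12 (E)-3-{4-(benzyloxy)-3-[5,7-bis(benzyloxy)-2-(4-methoxyphenyl)-4-oxo-4H-chromen-8-yl]phenyl}-N-methoxy-N-methylprop-2-enamide
Product: 15 6-[(E)-4-{4-(benzyloxy)-3-[5,7-bis(benzyloxy)-2-(4-methoxyphenyl)-4-oxo-4H-chromen-8-yl]phenyl}-2-oxobut-3-en-1-yl]-4-methoxy-2H-pyran-2-one, via (4-methoxy-2-oxo-2H-pyran-6-yl)methyllithium 14 (not isolated)
Conditions: 13 (2.2 equiv), LiN(iPr)2 (2.0 equiv), THF, −78 °C; then 12, −78 to −30 °C; aq. NH4Cl
Reagents that add atoms: none
Why: The methyl group of 13 is deprotonated to the extended enolate 14, which adds to the amide carbonyl in a Weinreb-type ketone synthesis; the lithium-chelated tetrahedral adduct persists until the quench, so neither over-addition nor proton transfer from the acidic product can occur. A slight deficit of amide base leaves no reagent strong enough to metalate C3 of the flavone, and at low temperature the flavone carbonyl should not compete with the chelating amide.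

Step 10
Reactants: 15 6-[(E)-4-{4-(benzyloxy)-3-[5,7-bis(benzyloxy)-2-(4-methoxyphenyl)-4-oxo-4H-chromen-8-yl]phenyl}-2-oxobut-3-en-1-yl]-4-methoxy-2H-pyran-2-one
Product: 17 (E)-3-{4-(benzyloxy)-3-[5,7-bis(benzyloxy)-2-(4-methoxyphenyl)-4-oxo-4H-chromen-8-yl]phenyl}-1-(2,6-dihydroxy-4-methoxyphenyl)prop-2-en-1-one, via ring-opened methyl 3-methoxy-5,7-dioxonona-2,8-dienoate 16 (not isolated)
Conditions: Mg(OCH3)2 (excess), CH3OH/THF, reflux; then cold dilute aq. HCl
Reagents that add atoms: none
Why: Magnesium-bound methoxide adds to the lactone carbonyl of 15 and opens the pyranone to ester 16, whose 2E enol-ether double bond, inherited from the ring, keeps ester carbon C1 and chain carbon C4 on the same side. The C6 methylene between the two ketones is the most acidic site, and its magnesium diketonate attacks C1 in an intramolecular Claisen acylation; loss of methoxide and enolisation then give aromatic ring A1 of 17. The closest known reaction type is the alkoxide-induced conversion of 6-(2-oxoalkyl)-4-methoxy-2-pyranones and of 3,5,7-triketo esters into acylphloroglucinols. Ring A1 closes in a 6-exo-trig mode (enolendo with respect to the C5–C6 enolate), the only carbocyclic closure open to the C6 nucleophile. No stereocenter is formed, and the E cinnamoyl double bond is carried through. The step needs C-acylation of C1 by C6 to win over aldol attack of C2 on the C7 ketone and over conjugate additions at C9: the methyl enol ether at C3 makes C2 part of a vinylogous carbonate that cannot become a carbanion, and magnesium chelation between the C5 and C7 oxygens localises the charge on C6 and lowers the acceptor strength of the enone. Aromatisation makes the closure irreversible, whereas re-lactonisation of 16 and addition of methoxide to the enone are reversible and only return material. The enol-ether oxygen ends as the 7-methoxy group and the ester and C5 oxygens as the two ortho hydroxyls, so unit 1 needs no selective methylation; any 17 that closes further to its flavanone is also converted to 18 in step 11.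

Step 11
Reactants: 17 (E)-3-{4-(benzyloxy)-3-[5,7-bis(benzyloxy)-2-(4-methoxyphenyl)-4-oxo-4H-chromen-8-yl]phenyl}-1-(2,6-dihydroxy-4-methoxyphenyl)prop-2-en-1-one
Product: 18 5,7-bis(benzyloxy)-8-[2-(benzyloxy)-5-(5-hydroxy-7-methoxy-4-oxo-4H-chromen-2-yl)phenyl]-2-(4-methoxyphenyl)-4H-chromen-4-one
Conditions: I2 (cat.), DMSO, 120 °C
Reagents that add atoms: none
Why: Oxidative cyclisation of a 2'-hydroxychalcone closes ring C1 at O1–C2 and sets the C2=C3 double bond; the two ortho hydroxyls are equivalent, so only one flavone can form and the remaining hydroxyl becomes the chelated 5-OH.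

Step 12
Reactants: 18 5,7-bis(benzyloxy)-8-[2-(benzyloxy)-5-(5-hydroxy-7-methoxy-4-oxo-4H-chromen-2-yl)phenyl]-2-(4-methoxyphenyl)-4H-chromen-4-one
Product: 19 putraflavone, 5,7-dihydroxy-8-[2-hydroxy-5-(5-hydroxy-7-methoxy-4-oxo-4H-chromen-2-yl)phenyl]-2-(4-methoxyphenyl)-4H-chromen-4-one
Conditions: BCl3, C6HMe5, CH2Cl2, −78 to 0 °C; then H2O
Reagents that add atoms: none
Why: Lewis-acid cleavage of aryl benzyl ethers, with pentamethylbenzene trapping the benzyl cation so that the phloroglucinol rings are not C-benzylated. The two methyl ethers are not peri to a carbonyl and should survive BCl3 at this temperature, and the cold aprotic medium cannot move the aryl group from C8 to C6.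

## Compound list

1 | 1-(2,4,6-trihydroxyphenyl)ethanone | CC(=O)c1c(O)cc(O)cc1O | starting material
2 | 1-[2,4-bis(benzyloxy)-6-hydroxyphenyl]ethanone | CC(=O)c1c(O)cc(OCc2ccccc2)cc1OCc1ccccc1 | intermediate
3 | 4-methoxybenzaldehyde | COc1ccc(C=O)cc1 | starting material
4 | (E)-1-[2,4-bis(benzyloxy)-6-hydroxyphenyl]-3-(4-methoxyphenyl)prop-2-en-1-one | COc1ccc(/C=C/C(=O)c2c(O)cc(OCc3ccccc3)cc2OCc2ccccc2)cc1 | intermediate
5 | 5,7-bis(benzyloxy)-2-(4-methoxyphenyl)-4H-chromen-4-one | COc1ccc(cc1)-c1cc(=O)c2c(OCc3ccccc3)cc(OCc3ccccc3)cc2o1 | intermediate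
6 | 5,7-bis(benzyloxy)-8-iodo-2-(4-methoxyphenyl)-4H-chromen-4-one | COc1ccc(cc1)-c1cc(=O)c2c(OCc3ccccc3)cc(OCc3ccccc3)c(I)c2o1 | intermediate
7 | 3-bromo-4-hydroxybenzaldehyde | O=Cc1ccc(O)c(Br)c1 | starting material
8 | 4-(benzyloxy)-3-bromobenzaldehyde | O=Cc1ccc(OCc2ccccc2)c(Br)c1 | intermediate
9 | 4-(benzyloxy)-3-(4,4,5,5-tetramethyl-1,3,2-dioxaborolan-2-yl)benzaldehyde | O=Cc1ccc(OCc2ccccc2)c(c1)B1OC(C)(C)C(C)(C)O1 | intermediate
10 | 4-(benzyloxy)-3-[5,7-bis(benzyloxy)-2-(4-methoxyphenyl)-4-oxo-4H-chromen-8-yl]benzaldehyde | COc1ccc(cc1)-c1cc(=O)c2c(OCc3ccccc3)cc(OCc3ccccc3)c(c2o1)-c1cc(C=O)ccc1OCc1ccccc1 | intermediate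
11 | diethyl {2-[methoxy(methyl)amino]-2-oxoethyl}phosphonate | CCOP(=O)(CC(=O)N(C)OC)OCC | starting material
12 | (E)-3-{4-(benzyloxy)-3-[5,7-bis(benzyloxy)-2-(4-methoxyphenyl)-4-oxo-4H-chromen-8-yl]phenyl}-N-methoxy-N-methylprop-2-enamide | COc1ccc(cc1)-c1cc(=O)c2c(OCc3ccccc3)cc(OCc3ccccc3)c(c2o1)-c1cc(/C=C/C(=O)N(C)OC)ccc1OCc1ccccc1 | intermediate
13 | 4-methoxy-6-methyl-2H-pyran-2-one | COC1=CC(=O)OC(C)=C1 | starting material
14 | (4-methoxy-2-oxo-2H-pyran-6-yl)methyllithium | COC1=CC(=O)OC(C[Li])=C1 | intermediate (not isolated)
15 | 6-[(E)-4-{4-(benzyloxy)-3-[5,7-bis(benzyloxy)-2-(4-methoxyphenyl)-4-oxo-4H-chromen-8-yl]phenyl}-2-oxobut-3-en-1-yl]-4-methoxy-2H-pyran-2-one | COC1=CC(=O)OC(CC(=O)/C=C/c2ccc(OCc3ccccc3)c(c2)-c2c(OCc3ccccc3)cc(OCc3ccccc3)c3c2oc(cc3=O)-c2ccc(OC)cc2)=C1 | intermediate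
16 | methyl (2E,8E)-9-{4-(benzyloxy)-3-[5,7-bis(benzyloxy)-2-(4-methoxyphenyl)-4-oxo-4H-chromen-8-yl]phenyl}-3-methoxy-5,7-dioxonona-2,8-dienoate | COC(=O)/C=C(/OC)CC(=O)CC(=O)/C=C/c1ccc(OCc2ccccc2)c(c1)-c1c(OCc2ccccc2)cc(OCc2ccccc2)c2c1oc(cc2=O)-c1ccc(OC)cc1 | intermediate (not isolated)
17 | (E)-3-{4-(benzyloxy)-3-[5,7-bis(benzyloxy)-2-(4-methoxyphenyl)-4-oxo-4H-chromen-8-yl]phenyl}-1-(2,6-dihydroxy-4-methoxyphenyl)prop-2-en-1-one | COc1cc(O)c(C(=O)/C=C/c2ccc(OCc3ccccc3)c(c2)-c2c(OCc3ccccc3)cc(OCc3ccccc3)c3c2oc(cc3=O)-c2ccc(OC)cc2)c(O)c1 | intermediate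
18 | 5,7-bis(benzyloxy)-8-[2-(benzyloxy)-5-(5-hydroxy-7-methoxy-4-oxo-4H-chromen-2-yl)phenyl]-2-(4-methoxyphenyl)-4H-chromen-4-one | COc1ccc(cc1)-c1cc(=O)c2c(OCc3ccccc3)cc(OCc3ccccc3)c(c2o1)-c1cc(ccc1OCc1ccccc1)-c1cc(=O)c2c(O)cc(OC)cc2o1 | intermediate
19 | putraflavone | COc1ccc(-c2cc(=O)c3c(O)cc(O)c(-c4cc(-c5cc(=O)c6c(O)cc(OC)cc6o5)ccc4O)c3o2)cc1 | target

## Step count and weak points

Total: 12 steps. Longest linear sequence: 10 steps (steps 1 to 4, then 7 to 12); steps 5 and 6 form the side branch.

Step 10, the key step. Deprotonation of the methylene of 15 spreads charge into the lactone and can slow its opening. That leaves time for conjugate addition at the cinnamoyl β-carbon and for hydrolytic loss of the ester carbon if moisture enters. The fallback gives up the pyranone and makes 17 by classical condensation, setting out from 10 and returning at 17: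
- 1-(2,6-dihydroxy-4-methoxyphenyl)ethanone F1 is protected with chloromethyl methyl ether and NaH in DMF as 1-[4-methoxy-2,6-bis(methoxymethoxy)phenyl]ethanone F2.
- Claisen–Schmidt condensation of F2 with 10 (KOH, EtOH/THF, rt) should give the bis(methoxymethyl) chalcone F3.
- Dilute HCl in CH3OH/THF at 40 °C removes both acetals and returns 17.

Step 9. The carbanion 14 may add to the pyranone carbonyl or to C2 of unit 2, or add in conjugate fashion to the enamide, since the amide is not a strong electrophile. The fallback uses an aldehyde, which is far more reactive than any of these; it sets out from 10 and returns at 15: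
- Wittig reaction of 10 with (triphenylphosphoranylidene)acetaldehyde in toluene at 80 °C gives the (E)-enal F4.
- Addition of 14 (from 13 and LiN(iPr)2) to F4 at −78 °C gives the racemic allylic alcohol F5.
- Dess–Martin periodinane in CH2Cl2 oxidises F5 to 15.

Step 7. Loss of boron from 9 by protonolysis under aqueous base may outrun transmetalation onto the hindered arylpalladium iodide, which then ends in reduction of the C8–I bond. The fallback is a base-free Stille coupling, setting out from 8 and returning at 10:
- 8 is stannylated with Me3SnSnMe3 and Pd(PPh3)4 in toluene at 100 °C to 4-(benzyloxy)-3-(trimethylstannyl)benzaldehyde F6.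
- F6 is coupled with 6 using Pd(PPh3)4, CuI and CsF in DMF at 50 °C to give 10.

Step 4. Iodination may spread to C6 or go on to the 6,8-diiodide, or a trace of acid may first free the 5-oxygen and so turn the attack to C6. The fallback places the iodine before the pyranone exists, where the free hydroxyl directs to its own ortho carbon, the later C8; it sets out from 2 and returns at 6:
- 2 is iodinated with NIS in CH2Cl2 with a trace of CF3CO2H to 1-[4,6-bis(benzyloxy)-2-hydroxy-3-iodophenyl]ethanone F7.
- Condensation of F7 with 3 (KOH, EtOH) gives the iodochalcone F8.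
- I2 (cat.) in DMSO at 120 °C closes F8 to 6.

Step 11. The free, activated ring A1 may be iodinated on the nucleus, and the HI formed may remove the peri benzyl ether of unit 2. The latter does not change the final product but splits the material. The fallback avoids iodine, setting out from 17 and returning at 18:
- NaOAc in refluxing EtOH closes 17 to the racemic flavanone F9.
- DDQ in refluxing 1,4-dioxane dehydrogenates F9 to 18.

## Further compounds

F1 | step 10 | 1-(2,6-dihydroxy-4-methoxyphenyl)ethanone | CC(=O)c1c(O)cc(OC)cc1O
F2 | step 10 | 1-[4-methoxy-2,6-bis(methoxymethoxy)phenyl]ethanone | CC(=O)c1c(OCOC)cc(OC)cc1OCOC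
F3 | step 10 | (E)-3-{4-(benzyloxy)-3-[5,7-bis(benzyloxy)-2-(4-methoxyphenyl)-4-oxo-4H-chromen-8-yl]phenyl}-1-[4-methoxy-2,6-bis(methoxymethoxy)phenyl]prop-2-en-1-one | COCOc1cc(OC)cc(OCOC)c1C(=O)/C=C/c1ccc(OCc2ccccc2)c(c1)-c1c(OCc2ccccc2)cc(OCc2ccccc2)c2c1oc(cc2=O)-c1ccc(OC)cc1
F4 | step 9 | (E)-3-{4-(benzyloxy)-3-[5,7-bis(benzyloxy)-2-(4-methoxyphenyl)-4-oxo-4H-chromen-8-yl]phenyl}prop-2-enal | O=C/C=C/c1ccc(OCc2ccccc2)c(c1)-c1c(OCc2ccccc2)cc(OCc2ccccc2)c2c1oc(cc2=O)-c1ccc(OC)cc1
F5 | step 9 | racemic 6-[(E)-4-{4-(benzyloxy)-3-[5,7-bis(benzyloxy)-2-(4-methoxyphenyl)-4-oxo-4H-chromen-8-yl]phenyl}-2-hydroxybut-3-en-1-yl]-4-methoxy-2H-pyran-2-one | COC1=CC(=O)OC(CC(O)/C=C/c2ccc(OCc3ccccc3)c(c2)-c2c(OCc3ccccc3)cc(OCc3ccccc3)c3c2oc(cc3=O)-c2ccc(OC)cc2)=C1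
F6 | step 7 | 4-(benzyloxy)-3-(trimethylstannyl)benzaldehyde | C[Sn](C)(C)c1cc(C=O)ccc1OCc1ccccc1
F7 | step 4 | 1-[4,6-bis(benzyloxy)-2-hydroxy-3-iodophenyl]ethanone | CC(=O)c1c(O)c(I)c(OCc2ccccc2)cc1OCc1ccccc1
F8 | step 4 | (E)-1-[4,6-bis(benzyloxy)-2-hydroxy-3-iodophenyl]-3-(4-methoxyphenyl)prop-2-en-1-one | COc1ccc(/C=C/C(=O)c2c(O)c(I)c(OCc3ccccc3)cc2OCc2ccccc2)cc1
F9 | step 11 | racemic 5,7-bis(benzyloxy)-8-[2-(benzyloxy)-5-(5-hydroxy-7-methoxy-4-oxochroman-2-yl)phenyl]-2-(4-methoxyphenyl)-4H-chromen-4-one | COc1cc(O)c2C(=O)CC(Oc2c1)c1ccc(OCc2ccccc2)c(c1)-c1c(OCc2ccccc2)cc(OCc2ccccc2)c2c1oc(cc2=O)-c1ccc(OC)cc1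
A1 | alternative 1 | protected putraflavone with 5-O-benzyl on unit 1, 4'-O-benzyl on ring B1, 5-O-methyl and 7-O-benzyl on unit 2 | COc1ccc(cc1)-c1cc(=O)c2c(OC)cc(OCc3ccccc3)c(c2o1)-c1cc(ccc1OCc1ccccc1)-c1cc(=O)c2c(OCc3ccccc3)cc(OC)cc2o1
A2 | alternative 1 | 1-[2-(benzyloxy)-6-fluoro-4-methoxyphenyl]-3-{4-(benzyloxy)-3-[7-(benzyloxy)-5-methoxy-2-(4-methoxyphenyl)-4-oxo-4H-chromen-8-yl]phenyl}propane-1,3-dione | COc1cc(F)c(C(=O)CC(=O)c2ccc(OCc3ccccc3)c(c2)-c2c(OCc3ccccc3)cc(OC)c3c2oc(cc3=O)-c2ccc(OC)cc2)c(OCc2ccccc2)c1
A3 | alternative 2 | protected putraflavone with 5-O-methyl in both units, 4'-O-benzyl on ring B1 and 7-O-(4-methoxybenzoyl) on unit 2 | COc1ccc(cc1)-c1cc(=O)c2c(OC)cc(OC(=O)c3ccc(OC)cc3)c(c2o1)-c1cc(ccc1OCc1ccccc1)-c1cc(=O)c2c(OC)cc(OC)cc2o1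
A4 | alternative 2 | triphenylphosphoranylidene-methyl ketone of the ring A2 aryl group, which bears 6-methoxy, 2,4-bis(4-methoxybenzoyloxy) and at C3 the 2-(benzyloxy)-5-(5,7-dimethoxy-4-oxo-4H-chromen-2-yl)phenyl group | COc1cc(OC(=O)c2ccc(OC)cc2)c(-c2cc(ccc2OCc2ccccc2)-c2cc(=O)c3c(OC)cc(OC)cc3o2)c(OC(=O)c2ccc(OC)cc2)c1C(=O)C=P(c1ccccc1)(c1ccccc1)c1ccccc1
A5 | alternative 3 | protected putraflavone with 5-O-methyl in both units, 4'-O-benzyl on ring B1 and 7-O-benzyl on unit 2 | COc1ccc(cc1)-c1cc(=O)c2c(OC)cc(OCc3ccccc3)c(c2o1)-c1cc(ccc1OCc1ccccc1)-c1cc(=O)c2c(OC)cc(OC)cc2o1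
A6 | alternative 3 | 2-iodo-3,5-dimethoxyphenol | COc1cc(O)c(I)c(OC)c1
A7 | alternative 3 | 7-(benzyloxy)-8-[2-(benzyloxy)-5-ethynylphenyl]-5-methoxy-2-(4-methoxyphenyl)-4H-chromen-4-one | C#Cc1ccc(OCc2ccccc2)c(c1)-c1c(OCc2ccccc2)cc(OC)c2c1oc(cc2=O)-c1ccc(OC)cc1
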